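In a one-step world the curve runs to the charge, 100%, and you need only its rate; here the second step can turn back, so first find the level where it stops.

| flask | substrate | reagent | temperature | remark | time |
|---|---|---|---|---|---|
| teal | 0.050 M | 0.125 M | 75 °C | run made earlier |  |
| ochre | 0.050 M | 0.062 M | 86 °C | run made earlier |  |
| violet | 0.050 M | 0.25 M | 75 °C | run made earlier |  |
| dusk | 0.050 M | 0.125 M (fed, over 25 s) |  | the addition at 50 °C, then warmed to 80 °C; the feed brings no volume worth counting | 2.0 min |
| midnight | 0.050 M | 0.125 M (fed, over 25 s) | 80 °C | all else is in the flask from the start; the feed brings no volume worth counting | 2.0 min |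
| noon | 0.050 M | 0.125 M | 80 °C | everything together at the start | 2.0 min |
| winter | 0.050 M (fed, over 25 s) | 0.125 M | 80 °C | all else is in the flask from the start; the feed brings no volume worth counting | 2.0 min |

| run | time / s | bis adduct / % |
|---|---|---|
| teal | 10.0 | 1.4 |
| teal | 20.0 | 3.3 |
| teal | 40.0 | 8.9 |
| teal | 80.0 | 14.4 |
| ochre | 10.0 | 0.8 |
| ochre | 20.0 | 2.7 |
| ochre | 40.0 | 6.4 |
| ochre | 80.0 | 8.6 |
| violet | 10.0 | 3.2 |
| violet | 20.0 | 10.7 |
| violet | 30.0 | 16.1 |
| violet | 50.0 | 26.8 |
| violet | 80.0 | 30.5 |

(standard deviation of a reading: 0.5 percentage points)

- percentages count the substrate that a species holds: one homo dimer counts as two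
- candidate steps: reagent + single product <-> bis adduct + by-product; 2 substrate -> homo dimer; substrate + reagent -> single product + by-product

- the best flask by amount of bis adduct, in percent of the substrate charged; "all alike" if 1.5 percentage points covers them all (dusk / midnight / noon / winter / all alike)
- amount of bis adduct at the end, in percent of the substrate charged, dusk
- amount of bis adduct at the end, in percent of the substrate charged, midnight
- amount of bis adduct at the end, in percent of the substrate charged, noon
- amount of bis adduct at the end, in percent of the substrate charged, winter

Draw the violet curve. It starts flat, with 3.2% at 10.0 s and then a rise larger than that, 7.5 percentage points, in the same time: single product has to stand first. The knee comes next: 11 points in 20.0 s, then 3.7 points in 30.0 s. So the rate dies with a time constant of about 17.0 s, and the tail adds up to a level near 31.4%, as a reading.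

At that level the forward and back rates cross: thermodynamic control. Count in fractions of the substrate charge, with the substrate spent: d is bis adduct, a is what the homo dimer leaves, ρ is reagent per substrate. Then single product is a−d, by-product a+d, and reagent ρ−a−d. The turn-back quotient, d(a+d) over (a−d)(ρ−a−d), comes to 0.163 for violet, taking a as whole.

For your flasks ρ is 2.50. The quotient gives a level of 15.9% with no homo dimer. With 20.0% lost to homo dimer it gives 16.5%, a shift smaller than the margin. Taking off the 25 s of feed leaves 5.58 time constants, as read at violet. My reckoning therefore says alike, near that level, though it was read at 75 °C with twice the reagent, and these flasks end at 80 °C.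

The forecast says all alike, since “the equilibrium bis barely moves”, with 17.5%, 17%, 17.5% and 18% for dusk, midnight, noon and winter, each above my level.

The flasks give 18.2%, 18.4%, 18.5% and 18.4% in that order: all alike.

    reagent + single product ⇌ bis adduct + by-product (K = 0.200, k = 0.110 M⁻¹ s⁻¹, Ea = 78.0 kJ mol⁻¹, ΔH = 19.0 kJ mol⁻¹)
    2 substrate → homo dimer (k = 0.0670 M⁻¹ s⁻¹, Ea = 53.0 kJ mol⁻¹)
    substrate + reagent → single product + by-product (k = 0.340 M⁻¹ s⁻¹, Ea = 71.0 kJ mol⁻¹)
    (constants at 80 °C)

Homo dimer at the end runs from 6.44% in winter to 14.0% in midnight. Noon's state at 20.0 min, with bis adduct 18.5% and homo dimer 8.28%, puts the quotient at 0.200. With that value and midnight's homo dimer, 14.0%, the level is 18.7%, and midnight at 20.0 min holds 18.7%.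

The runs come from a simulation for substances that don't exist, and the scatter is random.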